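**Retrosynthetic overview**
- The quaternary lactone carbon is disconnected at its C–CH2Ar bond: a benzyl radical (from an oxirane-bearing benzylsilane) adds to C-5 of a 4-aryl-5-methoxycarbonyl-furan-2,3-dione, whose ring becomes the 3-hydroxybutenolide.
- The furan-2,3-dione comes from an arylpyruvate enol silane and oxalyl chloride; the arylpyruvate comes from 4-bromophenol (as aryl Grignard) and methyl glycidate, then oxidation.
- The benzylsilane comes from ortho-prenylation of 4-bromophenol, silylation, Kumada coupling with Me3SiCH2MgCl and Shi epoxidation.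
- Ring order: oxirane first (fragment stage), then the five-membered lactone ring (as the furandione); the key step turns it into the butenolide and sets the quaternary centre. The last step removes the two aryl silyl ethers.

Assumption: racemic methyl glycidate and the commercial ether solution of Me3SiCH2MgCl are bought as such; TIPS = triisopropylsilyl.

**Step 1**
Reactants: 1 4-bromophenol; 2 1-bromo-3-methylbut-2-ene (prenyl bromide)
Product: 3 4-bromo-2-(3-methylbut-2-en-1-yl)phenol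
Conditions: NaH, toluene, 0 °C; then 2, rt, 16 h
Reagents that add atoms: none
Why: ortho-C-alkylation of the tight sodium phenoxide ion pair in a non-polar solvent (phenoxide C-prenylation); the para position is blocked by Br, and the O-prenyl ether and 2,6-diprenyl by-products are removed by chromatography.

**Step 2**
Reactants: 3 4-bromo-2-(3-methylbut-2-en-1-yl)phenol
Product: 4 [4-bromo-2-(3-methylbut-2-en-1-yl)phenoxy](triisopropyl)silane
Conditions: TIPSCl, imidazole, DMF, rt
Reagents that add atoms: chlorotriisopropylsilane, CC(C)[Si](Cl)(C(C)C)C(C)C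
Why: standard silyl ether formation; TIPS survives Grignard reagents, buffered Oxone and the photoredox step and leaves with fluoride.

**Step 3**
Reactants: 4 [4-bromo-2-(3-methylbut-2-en-1-yl)phenoxy](triisopropyl)silane; 5 (trimethylsilyl)methylmagnesium chloride
Product: 6 trimethyl({3-(3-methylbut-2-en-1-yl)-4-[(triisopropylsilyl)oxy]phenyl}methyl)silane
Conditions: PdCl2(dppf) (3 mol%), THF, 60 °C
Reagents that add atoms: none
Why: Kumada–Corriu coupling; the Grignard reagent has no β-hydrogen, and the prenyl alkene and aryl silyl ether do not react.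

**Step 4**
Reactants: 6 trimethyl({3-(3-methylbut-2-en-1-yl)-4-[(triisopropylsilyl)oxy]phenyl}methyl)silane
Product: 7 (2-{[(2R)-3,3-dimethyloxiran-2-yl]methyl}-4-[(trimethylsilyl)methyl]phenoxy)(triisopropyl)silane
Conditions: D-fructose-derived Shi ketone (30 mol%), Oxone, K2CO3, Bu4NHSO4 (cat.), Na2B4O7/EDTA buffer, MeCN–DMM, 0 °C
Reagents that add atoms: Oxone (potassium peroxymonosulfate), [K+].[O-]S(=O)(=O)OO
Why: Shi asymmetric epoxidation; the chiral dioxirane attacks the trisubstituted alkene through the spiro transition state from the face that gives the (R)-oxirane, and the aryl silyl ether and C–Si bond are inert to buffered Oxone.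

**Step 5**
Reactants: 1 4-bromophenol
Product: 8 (4-bromophenoxy)(triisopropyl)silane
Conditions: TIPSCl, imidazole, DMF, rt
Reagents that add atoms: chlorotriisopropylsilane, CC(C)[Si](Cl)(C(C)C)C(C)C
Why: standard silyl ether formation, needed so that the phenol tolerates the Grignard step and oxalyl chloride.

**Step 6**
Reactants: 8 (4-bromophenoxy)(triisopropyl)silane; 9 methyl oxirane-2-carboxylate (racemic methyl glycidate)
Product: 11 methyl (2RS)-2-hydroxy-3-{4-[(triisopropylsilyl)oxy]phenyl}propanoate, via aryl Grignard reagent 10 (not isolated)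
Conditions: Mg, THF, 45 °C; then CuI (10 mol%), 9, −40 → −20 °C; aq. NH4Cl
Reagents that add atoms: none
Why: magnesium insertion, then copper-catalysed SN2 opening of the glycidate at the unsubstituted C-3 (faster than ester addition at −40 °C); the racemic carbinol centre is removed in the next step.

**Step 7**
Reactants: 11 methyl (2RS)-2-hydroxy-3-{4-[(triisopropylsilyl)oxy]phenyl}propanoate
Product: 12 methyl 2-oxo-3-{4-[(triisopropylsilyl)oxy]phenyl}propanoate
Conditions: Dess–Martin periodinane, CH2Cl2, 0 °C → rt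
Reagents that add atoms: none
Why: Dess–Martin oxidation of the α-hydroxy ester to the α-keto ester under non-basic conditions, which avoids aldol self-condensation of the enolisable arylpyruvate.

**Step 8**
Reactants: 12 methyl 2-oxo-3-{4-[(triisopropylsilyl)oxy]phenyl}propanoate; 13 oxalyl chloride
Product: 15 methyl 4,5-dioxo-3-{4-[(triisopropylsilyl)oxy]phenyl}-4,5-dihydrofuran-2-carboxylate, via silyl enol ether 14 (not isolated)
Conditions: TMSCl, Et3N, CH2Cl2, 0 °C; filter, evaporate; 13, Et2O, 0 °C → rt; evaporate, use at once under Ar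
Reagents that add atoms: none
Why: silyl enol ether/oxalyl chloride annulation (furan-2,3-dione synthesis): C-acylation at the benzylic enol carbon, loss of Me3SiCl, then O-acylation by the second acid chloride closes the five-membered dione ring.

**Step 9**
Reactants: 15 methyl 4,5-dioxo-3-{4-[(triisopropylsilyl)oxy]phenyl}-4,5-dihydrofuran-2-carboxylate; 7 (2-{[(2R)-3,3-dimethyloxiran-2-yl]methyl}-4-[(trimethylsilyl)methyl]phenoxy)(triisopropyl)silane
Product: 17 methyl (2R)-2-[(3-{[(2R)-3,3-dimethyloxiran-2-yl]methyl}-4-[(triisopropylsilyl)oxy]phenyl)methyl]-4-hydroxy-5-oxo-3-{4-[(triisopropylsilyl)oxy]phenyl}-2,5-dihydrofuran-2-carboxylate, via trimethylsilyl enol ether 16 (not isolated)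
Conditions: 15 (1.3 equiv), Ni(OTf)2 (10 mol%), chiral C2-symmetric N,N′-dioxide ligand (11 mol%), 9-mesityl-10-methylacridinium perchlorate (2 mol%), 4 Å MS, CH2Cl2–MeCN, 450 nm LEDs, −30 °C; then MeOH, pH 7 buffer, 0 °C
Reagents that add atoms: none
Why: Proposed new method: the excited acridinium oxidises the electron-rich benzylsilane 7 (about +1.3 V), loss of the silyl group gives a benzyl radical, and this adds Giese-fashion to C-5 of the Ni(II)-chelated (O-2/O-3, isatin-like) furan-2,3-dione, the only alkene carbon whose attack leaves a benzylic α-keto radical; reduction by the acridinyl radical and O-silylation give 16, with the N,N′-dioxide pocket shielding one face of the flat ring so that the (2R) quaternary centre is set here (ligand antipode to be fixed by screening; the oxirane centre is untouched); the closest known reaction types are photoinduced-electron-transfer benzylation of electron-poor alkenes with benzylsilanes and chiral-Lewis-acid-controlled enantioselective Giese additions to chelating acceptors.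

**Step 10**
Reactants: 17 methyl (2R)-2-[(3-{[(2R)-3,3-dimethyloxiran-2-yl]methyl}-4-[(triisopropylsilyl)oxy]phenyl)methyl]-4-hydroxy-5-oxo-3-{4-[(triisopropylsilyl)oxy]phenyl}-2,5-dihydrofuran-2-carboxylate
Product: 18 methyl (2R)-2-[(3-{[(2R)-3,3-dimethyloxiran-2-yl]methyl}-4-hydroxyphenyl)methyl]-4-hydroxy-3-(4-hydroxyphenyl)-5-oxo-2,5-dihydrofuran-2-carboxylate
Conditions: TBAF/AcOH (1:1, 2.4 equiv), THF, 0 °C; pH 7 buffer
Reagents that add atoms: none
Why: fluoride cleavage of the two aryl silyl ethers; acetic acid protonates each phenoxide as it forms so the ring-B phenol does not open the neighbouring oxirane, and the lactone, methyl ester and both stereocentres are untouched.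

**Compound list**
1 | 4-bromophenol | Oc1ccc(Br)cc1 | starting material
2 | 1-bromo-3-methylbut-2-ene | CC(C)=CCBr | starting material
3 | 4-bromo-2-(3-methylbut-2-en-1-yl)phenol | CC(C)=CCc1cc(Br)ccc1O | intermediate
4 | [4-bromo-2-(3-methylbut-2-en-1-yl)phenoxy](triisopropyl)silane | CC(C)=CCc1cc(Br)ccc1O[Si](C(C)C)(C(C)C)C(C)C | intermediate
5 | (trimethylsilyl)methylmagnesium chloride | C[Si](C)(C)C[Mg]Cl | starting material
6 | trimethyl({3-(3-methylbut-2-en-1-yl)-4-[(triisopropylsilyl)oxy]phenyl}methyl)silane | CC(C)=CCc1cc(C[Si](C)(C)C)ccc1O[Si](C(C)C)(C(C)C)C(C)C | intermediate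
7 | (2-{[(2R)-3,3-dimethyloxiran-2-yl]methyl}-4-[(trimethylsilyl)methyl]phenoxy)(triisopropyl)silane | C[Si](C)(C)Cc1ccc(O[Si](C(C)C)(C(C)C)C(C)C)c(C[C@H]2OC2(C)C)c1 | intermediate
8 | (4-bromophenoxy)(triisopropyl)silane | Brc1ccc(O[Si](C(C)C)(C(C)C)C(C)C)cc1 | intermediate
9 | methyl oxirane-2-carboxylate (racemic) | COC(=O)C1CO1 | starting material
10 | {4-[(triisopropylsilyl)oxy]phenyl}magnesium bromide (not isolated) | Br[Mg]c1ccc(O[Si](C(C)C)(C(C)C)C(C)C)cc1 | intermediate
11 | methyl (2RS)-2-hydroxy-3-{4-[(triisopropylsilyl)oxy]phenyl}propanoate (racemic) | COC(=O)C(O)Cc1ccc(O[Si](C(C)C)(C(C)C)C(C)C)cc1 | intermediate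
12 | methyl 2-oxo-3-{4-[(triisopropylsilyl)oxy]phenyl}propanoate | COC(=O)C(=O)Cc1ccc(O[Si](C(C)C)(C(C)C)C(C)C)cc1 | intermediate
13 | oxalyl chloride | ClC(=O)C(Cl)=O | starting material
14 | methyl (2Z)-3-{4-[(triisopropylsilyl)oxy]phenyl}-2-[(trimethylsilyl)oxy]prop-2-enoate (not isolated) | COC(=O)/C(O[Si](C)(C)C)=C/c1ccc(O[Si](C(C)C)(C(C)C)C(C)C)cc1 | intermediate
15 | methyl 4,5-dioxo-3-{4-[(triisopropylsilyl)oxy]phenyl}-4,5-dihydrofuran-2-carboxylate | COC(=O)C1=C(c2ccc(O[Si](C(C)C)(C(C)C)C(C)C)cc2)C(=O)C(=O)O1 | intermediate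
16 | methyl (2R)-2-[(3-{[(2R)-3,3-dimethyloxiran-2-yl]methyl}-4-[(triisopropylsilyl)oxy]phenyl)methyl]-5-oxo-3-{4-[(triisopropylsilyl)oxy]phenyl}-4-[(trimethylsilyl)oxy]-2,5-dihydrofuran-2-carboxylate (not isolated) | COC(=O)[C@]1(Cc2ccc(O[Si](C(C)C)(C(C)C)C(C)C)c(C[C@H]3OC3(C)C)c2)OC(=O)C(O[Si](C)(C)C)=C1c1ccc(O[Si](C(C)C)(C(C)C)C(C)C)cc1 | intermediate
17 | methyl (2R)-2-[(3-{[(2R)-3,3-dimethyloxiran-2-yl]methyl}-4-[(triisopropylsilyl)oxy]phenyl)methyl]-4-hydroxy-5-oxo-3-{4-[(triisopropylsilyl)oxy]phenyl}-2,5-dihydrofuran-2-carboxylate | COC(=O)[C@]1(Cc2ccc(O[Si](C(C)C)(C(C)C)C(C)C)c(C[C@H]3OC3(C)C)c2)OC(=O)C(O)=C1c1ccc(O[Si](C(C)C)(C(C)C)C(C)C)cc1 | intermediate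
18 | methyl (2R)-2-[(3-{[(2R)-3,3-dimethyloxiran-2-yl]methyl}-4-hydroxyphenyl)methyl]-4-hydroxy-3-(4-hydroxyphenyl)-5-oxo-2,5-dihydrofuran-2-carboxylate | COC(=O)[C@]1(Cc2ccc(O)c(C[C@H]3OC3(C)C)c2)OC(=O)C(O)=C1c1ccc(O)cc1 | target

**Totals**
Total step count: 10. Longest linear sequence: 6 steps (steps 5, 6, 7, 8, 9, 10; the other arm, steps 1, 2, 3, 4, 9, 10, is equally long).

**Steps most likely to fail, with fallbacks**

Step 9 is the least certain. The radical addition to a furan-2,3-dione is new, a cyclic 1,2-dione is a weak chelator, so face control and a racemic background reaction are open questions, and the oxirane of 7 must survive the Lewis acid. The fallback makes the same radical C–C bond on an open-chain 2-oxo-3-enoate, which binds chiral Lewis acids in the established two-point α-keto-ester mode. It sets out from 12. MgCl2/Et3N and methyl chlorooxoacetate give dimethyl (2Z)-2-hydroxy-4-oxo-3-{4-[(triisopropylsilyl)oxy]phenyl}pent-2-enedioate F1. TMSCl/Et3N caps the enol as dimethyl (2Z)-4-oxo-3-{4-[(triisopropylsilyl)oxy]phenyl}-2-[(trimethylsilyl)oxy]pent-2-enedioate F2. Photoredox addition of the benzyl radical from 7 to the β-carbon of F2 under the same chiral Ni(II) complex, with silyl transfer to the new enolate, gives dimethyl (2R,3E)-2-[(3-{[(2R)-3,3-dimethyloxiran-2-yl]methyl}-4-[(triisopropylsilyl)oxy]phenyl)methyl]-3-{4-[(triisopropylsilyl)oxy]phenyl}-2,4-bis[(trimethylsilyl)oxy]pent-3-enedioate F3. Buffered fluoride (KF/AcOH, MeOH, 0 °C) removes both trimethylsilyl groups, and the free tertiary alcohol lactonises onto the distal ester without passing through a retro-aldol-prone alkoxide. The route is rejoined at 17.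

Step 8 is the second risk: the furandione is a moisture-sensitive activated enol ester, and the one-pot double acylation may stop at the O-acylated enol. The fallback builds the ring by stepwise C-acylation and cyclodehydration. It sets out from 12. MgCl2/Et3N and tert-butyl chlorooxoacetate give 1-tert-butyl 5-methyl (3Z)-4-hydroxy-2-oxo-3-{4-[(triisopropylsilyl)oxy]phenyl}pent-3-enedioate F4. TFA in CH2Cl2 at 0 °C removes the tert-butyl ester to give (3Z)-4-hydroxy-5-methoxy-2,5-dioxo-3-{4-[(triisopropylsilyl)oxy]phenyl}pent-3-enoic acid F5. DCC in CH2Cl2 at 0 °C closes the enol oxygen onto the acid (the classical aroylpyruvic acid to furan-2,3-dione cyclodehydration). The route is rejoined at 15.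

Step 10 is the third risk: fluoride frees a phenol ortho to the oxirane, and cyclisation to a dihydrobenzofuran or chroman is the known failure even with buffering. The fallback carries the ring-B phenol as a benzyl ether and unveils it last by neutral hydrogenolysis. It sets out from 3.
- BnBr/K2CO3 in DMF gives 1-(benzyloxy)-4-bromo-2-(3-methylbut-2-en-1-yl)benzene F6.
- Kumada coupling with 5 gives {[4-(benzyloxy)-3-(3-methylbut-2-en-1-yl)phenyl]methyl}trimethylsilane F7.
- Shi epoxidation gives [(4-(benzyloxy)-3-{[(2R)-3,3-dimethyloxiran-2-yl]methyl}phenyl)methyl]trimethylsilane F8.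
- Coupling with 15 under the conditions of step 9 gives methyl (2R)-2-[(4-(benzyloxy)-3-{[(2R)-3,3-dimethyloxiran-2-yl]methyl}phenyl)methyl]-5-oxo-3-{4-[(triisopropylsilyl)oxy]phenyl}-4-[(trimethylsilyl)oxy]-2,5-dihydrofuran-2-carboxylate F9.
- Methanolysis gives methyl (2R)-2-[(4-(benzyloxy)-3-{[(2R)-3,3-dimethyloxiran-2-yl]methyl}phenyl)methyl]-4-hydroxy-5-oxo-3-{4-[(triisopropylsilyl)oxy]phenyl}-2,5-dihydrofuran-2-carboxylate F10.
- TBAF/AcOH now frees only the ring-A phenol, far from the oxirane, giving methyl (2R)-2-[(4-(benzyloxy)-3-{[(2R)-3,3-dimethyloxiran-2-yl]methyl}phenyl)methyl]-4-hydroxy-3-(4-hydroxyphenyl)-5-oxo-2,5-dihydrofuran-2-carboxylate F11.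
- H2 (1 atm), Pd/C, EtOAc cleaves the benzyl ether; the non-benzylic oxirane and the tetrasubstituted enol lactone are expected to survive. The route is rejoined at 18.

**Further compounds**
F1 | step 9 | dimethyl (2Z)-2-hydroxy-4-oxo-3-{4-[(triisopropylsilyl)oxy]phenyl}pent-2-enedioate | COC(=O)/C(O)=C(/C(=O)C(=O)OC)c1ccc(O[Si](C(C)C)(C(C)C)C(C)C)cc1
F2 | step 9 | dimethyl (2Z)-4-oxo-3-{4-[(triisopropylsilyl)oxy]phenyl}-2-[(trimethylsilyl)oxy]pent-2-enedioate | COC(=O)/C(O[Si](C)(C)C)=C(/C(=O)C(=O)OC)c1ccc(O[Si](C(C)C)(C(C)C)C(C)C)cc1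
F3 | step 9 | dimethyl (2R,3E)-2-[(3-{[(2R)-3,3-dimethyloxiran-2-yl]methyl}-4-[(triisopropylsilyl)oxy]phenyl)methyl]-3-{4-[(triisopropylsilyl)oxy]phenyl}-2,4-bis[(trimethylsilyl)oxy]pent-3-enedioate | COC(=O)[C@](Cc1ccc(O[Si](C(C)C)(C(C)C)C(C)C)c(C[C@H]2OC2(C)C)c1)(O[Si](C)(C)C)/C(c1ccc(O[Si](C(C)C)(C(C)C)C(C)C)cc1)=C(/O[Si](C)(C)C)C(=O)OC
F4 | step 8 | 1-tert-butyl 5-methyl (3Z)-4-hydroxy-2-oxo-3-{4-[(triisopropylsilyl)oxy]phenyl}pent-3-enedioate | COC(=O)/C(O)=C(/C(=O)C(=O)OC(C)(C)C)c1ccc(O[Si](C(C)C)(C(C)C)C(C)C)cc1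
F5 | step 8 | (3Z)-4-hydroxy-5-methoxy-2,5-dioxo-3-{4-[(triisopropylsilyl)oxy]phenyl}pent-3-enoic acid | COC(=O)/C(O)=C(/C(=O)C(=O)O)c1ccc(O[Si](C(C)C)(C(C)C)C(C)C)cc1
F6 | step 10 | 1-(benzyloxy)-4-bromo-2-(3-methylbut-2-en-1-yl)benzene | CC(C)=CCc1cc(Br)ccc1OCc1ccccc1
F7 | step 10 | {[4-(benzyloxy)-3-(3-methylbut-2-en-1-yl)phenyl]methyl}trimethylsilane | CC(C)=CCc1cc(C[Si](C)(C)C)ccc1OCc1ccccc1
F8 | step 10 | [(4-(benzyloxy)-3-{[(2R)-3,3-dimethyloxiran-2-yl]methyl}phenyl)methyl]trimethylsilane | C[Si](C)(C)Cc1ccc(OCc2ccccc2)c(C[C@H]2OC2(C)C)c1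
F9 | step 10 | methyl (2R)-2-[(4-(benzyloxy)-3-{[(2R)-3,3-dimethyloxiran-2-yl]methyl}phenyl)methyl]-5-oxo-3-{4-[(triisopropylsilyl)oxy]phenyl}-4-[(trimethylsilyl)oxy]-2,5-dihydrofuran-2-carboxylate | COC(=O)[C@]1(Cc2ccc(OCc3ccccc3)c(C[C@H]3OC3(C)C)c2)OC(=O)C(O[Si](C)(C)C)=C1c1ccc(O[Si](C(C)C)(C(C)C)C(C)C)cc1
F10 | step 10 | methyl (2R)-2-[(4-(benzyloxy)-3-{[(2R)-3,3-dimethyloxiran-2-yl]methyl}phenyl)methyl]-4-hydroxy-5-oxo-3-{4-[(triisopropylsilyl)oxy]phenyl}-2,5-dihydrofuran-2-carboxylate | COC(=O)[C@]1(Cc2ccc(OCc3ccccc3)c(C[C@H]3OC3(C)C)c2)OC(=O)C(O)=C1c1ccc(O[Si](C(C)C)(C(C)C)C(C)C)cc1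
F11 | step 10 | methyl (2R)-2-[(4-(benzyloxy)-3-{[(2R)-3,3-dimethyloxiran-2-yl]methyl}phenyl)methyl]-4-hydroxy-3-(4-hydroxyphenyl)-5-oxo-2,5-dihydrofuran-2-carboxylate | COC(=O)[C@]1(Cc2ccc(OCc3ccccc3)c(C[C@H]3OC3(C)C)c2)OC(=O)C(O)=C1c1ccc(O)cc1
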